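(The runs stem from a simulated flask with constants of no real substance; the scatter is artificial.)

The vessel is closed and stirred, and its Pdt curves bend over early, so before the next charge I want to know where a flask stops.

| flask | Sbt | Ctl | time |
|---|---|---|---|
| violet | 0.800 M | 0.00160 M |  |
| grey | 1.20 M | 0.00160 M |  |
| red | 0.400 M | 8.00 × 10⁻⁴ M | 31 min |

| run | time / min | [Pdt] / M |
|---|---|---|
| violet run | 1.8 | 0.094 |
| violet run | 5.3 | 0.228 |
| violet run | 10 | 0.383 |
| violet run | 16 | 0.517 |
| violet run | 23 | 0.620 |
| violet run | 31 | 0.681 |
| grey run | 1.8 | 0.088 |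
| grey run | 5.3 | 0.224 |
| grey run | 10 | 0.368 |
| grey run | 16 | 0.482 |
| grey run | 23 | 0.573 |
| grey run | 31 | 0.637 |

(each reading ± 0.006 M)

- the exponent of [Sbt] in the starting rate at the charge of the violet run (at the point where two percent of the Sbt have become Pdt) (one fixed amount of Pdt, the same in the runs compared)
- Pdt in the red run at 31 min, as a share of the Sbt charged

- Overall: Sbt -> Pdt, with Ctl as catalyst.
- Constant volume, constant temperature.
- The analysis sees a species whether free or bound.
- An order is taken over about fifteen percent of the charge, up and down.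

The first readings of violet and grey, 0.094 M and 0.088 M, differ by 0.00600 M at a scatter of 0.006 M, so the order in [Sbt] reads near zero. Grey is the clearer run. By 31 min it has turned 53.1% of its Sbt, yet its rate has dropped 6.11-fold, from 0.0489 M min⁻¹ in the first interval to 0.00800 M min⁻¹ in the last. I therefore treat the fall as exponential catalyst deactivation, with the interval midpoints 26.1 min apart:

decay constant = ln(0.0489 M min⁻¹ / 0.00800 M min⁻¹) / 26.1 min = 0.0694 min⁻¹

rate at zero time = 0.0520 M min⁻¹

ceiling = 0.0520 M min⁻¹ / 0.0694 min⁻¹ = 0.750 M

I read this ceiling as an estimate of the total Pdt that the Ctl charged to grey makes over its working life, provided Sbt lasts. It stands lower than violet's charge of 0.800 M.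

Red has half the Ctl of violet, and violet and grey share one Ctl charge of 0.00160 M, so comparing those two gives no power of [Ctl] in the rate. Keeping the decay constant, 88.4% of the ceiling is made by 31 min:

first power: 0.375 M ceiling, 82.9% of the charge

second power: 0.188 M ceiling, 41.4% of the charge

These differ by 0.166 M, against a scatter of 0.006 M, so I leave red as charged and read it at 31 min. I commit to the first power, 82.9%.

The forecast, by its own reckoning, gives an order of −0.15 (−0.4 to 0.1) and 82% for red (71% to 93%): “So the rate hardly depends on [Sbt].”

The order comes to 0.0082, and red gives 45.6% at 31 min, or 0.183 M, near a quarter of grey's ceiling and close to the second-power 41.4%, while the apparent order in [Ctl] early in violet stands at 2.0.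

    Ctl + Sbt ⇌ Ctl.Sbt, settled at all times (9.190 M⁻¹)
    Ctl.Sbt + Ctl → Pdt + 2 Ctl (82200 M⁻¹ min⁻¹)
    2 Sbt ⇌ Sbt2, settled at all times (31.80 M⁻¹)
    Ctl + Sbt → J + Sbt (0.6720 M⁻¹ min⁻¹)

In violet, Ctl.Sbt + Ctl makes Pdt while Ctl + Sbt makes J alongside it. Violet has the Ctl charge of grey, and the curve with grey's ceiling of 0.750 M reaches half of violet's charge at 11.0 min, with the violet flask there at 10.9 min.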